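The numbers in the tables stem from a simulated flask on assumed constants; scatter was added.

I start with the protic impurity.

| flask | free monomer | protic impurity | initiator | remark | time |
|---|---|---|---|---|---|
| dawn | 22 mM | 22 mM | 3.8 mM | run made earlier |  |
| autumn | 88 mM | 22 mM | 3.8 mM | run made earlier |  |
| winter | 44 mM | 22 mM | 1.9 mM | run made earlier |  |
| cedar | 44 mM | 22.0 mM | 3.8 mM |  | 25 min |
| birch | 44 mM | 22.0 mM | 3.8 mM |  | 100 min |

| run | time / min | monomer in chains / % |
|---|---|---|
| dawn | 1.33 | 3 |
| dawn | 2.00 | 7 |
| dawn | 3.00 | 10 |
| dawn | 5.00 | 11 |
| dawn | 10.0 | 11 |
| dawn | 15.0 | 12 |
| autumn | 1.00 | 8 |
| autumn | 3.00 | 20 |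
| autumn | 5.00 | 31 |
| autumn | 8.00 | 46 |
| autumn | 12.0 | 53 |
| autumn | 15.0 | 59 |
| winter | 1.33 | 5 |
| winter | 4.00 | 10 |
| winter | 8.00 | 21 |
| winter | 10.0 | 19 |
| winter | 15.0 | 26 |

(each reading ± 2 percentage points)

1. which of the two ends with the longer chains by the average number of monomer units in a chain (chains begun, living or dead) ("neither" if they lie within 10%) (cedar / birch / neither)
2. average number of monomer units in a chain (chains begun, living or dead) at the end, cedar
3. average number of monomer units in a chain (chains begun, living or dead) at the end, birch

- the average divides the monomer in chains by the number of chains begun, living and dead together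
- steps that have been proposed: monomer in chains + living end -> free monomer + living end; free monomer + living end -> monomer in chains + living end; protic impurity + free monomer -> quenched substrate; free monomer + initiator -> living end + monomer in chains
- the earlier runs do not show the number of chains; that part of a forecast is a guess

How much free monomer reaches the chains? The dawn run charges 22 mM of free monomer against 22 mM of protic impurity, and its monomer in chains reads 11% at 5.00 min and 12% at 15.0 min. The autumn run, with 88 mM against the same impurity, reaches 59% at 15.0 min. So I read the impurity as taking free monomer one for one, and early.

How many chains share the rest? I guess one per initiator, which no reading shows. My rule is then the monomer budget per chain, c(free monomer) minus c(protic impurity), divided by c(initiator): 5.79 units for cedar and birch alike.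

Is there time to spend it? I treat growth as pseudo-first-order. In the autumn run, with the same initiator, 78.7% of the usable monomer is in chains at 15.0 min, which reads as a half-life of 6.73 min. By this reckoning cedar spends 92.4% of its budget, or 5.35 units, and birch, after 14.9 half-lives, reaches 5.79. They differ by 8.23%, less than 10%, so I say neither.

The forecast also says neither, with 5.4 for cedar and 5.8 for birch, and adds “Depropagation shows no visible effect”.

Cedar ends at 4.97 and birch at 5.06, so the answer is neither.

    monomer in chains + living end → free monomer + living end, rate k1*[living end] as long as [monomer in chains] is above zero (k = 0.0933 /min)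
    free monomer + living end → monomer in chains + living end, rate k2*[living end]*[free monomer] (k = 33.4 /M/min)
    protic impurity + free monomer → quenched substrate (k = 32.3 /M/min)
    free monomer + initiator → living end + monomer in chains (k = 15.6 /M/min)

In birch at 100 min, monomer in chains is made, each step taken net, 1.00 times as fast as it is used up, and free monomer stands at 6.3% of its charge, or 2.79 mM. Divided by c(initiator), that is 0.735 units, and the budget less this gives 5.05. Cedar ends with 8.14% of its free monomer left and birch with 6.34%.

In the neighbour like birch but charged with 110 mM of free monomer, the budget is 23.2 units. That flask gives 22.4, with 2.5% of its free monomer left.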